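Assumption: the SMILES is read as [(1S,2R,5R,6S)-6-acetoxy-5-(benzoyloxy)-1,2-dihydroxycyclohex-3-en-1-yl]methyl benzoate. For the discussion the ring is numbered C1 (quaternary carbinol), C2 (acetoxy carbon), C3 (benzoyloxy carbon), C4=C5, C6 (free carbinol) in every intermediate; α is the ring face of the C1 hydroxyl, β the face of the C1 CH2O arm. The bacterial strain of step 1 is treated as a biocatalyst and benzoic acid as the commercial starting material.

## Structural features

The target is one cyclohexene ring: C1 is a quaternary carbinol with a CH2OBz arm, C2 carries the acetate, C3 a benzoate, C4=C5 is the ring alkene and C6 a free allylic hydroxyl. The four stereocentres are contiguous (C6–C1–C2–C3) and every vicinal oxygen pair is trans (6β-OH, 1α-OH, 2β-OAc, 3α-OBz), so the allylic oxygens at C3 and C6 are also trans across the alkene and there is no cis-diol anywhere. Fragile points are the three esters (the C2 acetate and the primary benzoate can migrate to the free C1 and C6 hydroxyls under base), the two allylic C–O bonds at C3 and C6 (ionisation, SN2′), and the tendency of oxygenated cyclohexadiene intermediates to aromatise under acid. The real difficulty is twofold: the fully substituted carbinol C1 must be set in the absolute sense between two oxygenated carbons, and five oxygens must end in three different states (two benzoates, one acetate, two free hydroxyls, one of them secondary). The feature the key step exploits is that C1, its exocyclic carbon and C2–C6 are the seven carbons of benzoic acid, and the C1(OH)–C2(O) pair is the ipso/ortho pattern that a benzoate dioxygenase installs. This leaves a C3=C4–C5=C6 diene exactly where the two remaining oxygens (C3, C6) and the C4=C5 alkene are needed. The enzyme sets C1 correctly but C2 cis to it, so C2 is first used to steer a face-selective 1,4-oxygenation and is then inverted, together with C3, by an epoxide transposition. In one sentence, the route is the benzoate dioxygenase cis-dihydroxylation of benzoic acid to a homochiral cyclohexadiene cis-diol acid, which does not describe the carbohydrate/ring-closing-metathesis or quinic acid routes that come to mind first.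

## Logic of the disconnections

14 ⇒ 13. Cut: the O–Si bond at C6, added in the reverse sense. Reason: the C6 hydroxyl must be free at the end while C2 is acetylated, and the two secondary hydroxyls cannot be told apart by direct acylation. Gain: the last step is a deprotection that touches no stereocentre. Demand: desilylation under weakly acidic fluoride conditions so that no ester migrates.

13 ⇒ 12. Cut: the acetyl C–O bond at C2. Reason: in 12 the C2 hydroxyl is the only acylable one (C1 is tertiary, C6 is silylated). Gain: no selectivity problem. Demand: mild acylation that leaves the tertiary hydroxyl alone.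

12 ⇒ 11 + 1. Cut: the C3–O bond to the benzoate. Reason: the trans C2/C3 pair is the signature of an epoxide opened at its allylic carbon. Gain: two stereocentres collapse into one cis-epoxide and the second benzoate comes from the starting material itself. Demand: SN2 attack at C3 with inversion, not at C2 and not at C5 in the SN2′ sense.

11 ⇒ 10. Cut: the O–Si bond at C6 (protection). Reason: the free C6 hydroxyl of 10 must be masked before the second secondary hydroxyl appears. Demand: silylation of the secondary hydroxyl in the presence of the tertiary one.

10 ⇒ 8 (through 9). Cut: the C2–O bond of the epoxide and, before it, the O–O bond. Reason: the epoxide oxygen is the C3 oxygen of a peroxide bridge; when it displaces a C2 sulfonate it inverts the one centre the enzyme set with the wrong relative sense. Gain: the C2 problem is solved intramolecularly at a neopentyl-type carbon where an external nucleophile would fail, and both peroxide oxygens are used. Demand: C3–O and the C2 leaving group must be trans, and no other hydroxyl may compete.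

8 ⇒ 7 ⇒ 6. Cut: the S–O bond at C2, then the ketal C–O bonds. Reason: the C2 oxygen can only become a leaving group once the diene is gone (a dienyl sulfonate would ionise and aromatise), and only while the C3 oxygen is still tied up in the peroxide. Demand: ketal hydrolysis that spares the peroxide, and mesylation of the secondary hydroxyl only.

6 ⇒ 5. Cut: the C3–O and C6–O bonds. Reason: a [4+2] cycloaddition of singlet oxygen places both oxygens on one face and leaves the C4=C5 alkene. Gain: two stereocentres and the alkene position in one step from a planar diene. Demand: addition to the β face, anti to the ketal.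

5 ⇒ 4 ⇒ 3 ⇒ 2. Cut: the benzoate C–O bond, the C–H bonds of the CH2O arm (carboxyl reduction) and the ketal. Reason: the ketal is needed both for handling and as the face-blocking element. Gain: functional group changes only. Demand: no acid strong enough to aromatise the diene.

2 ⇒ 1. Cut: the C1–O and C2–O bonds (key disconnection). Reason: a dearomatising ipso/ortho cis-dihydroxylation creates the quaternary carbinol, the full carbon skeleton and the diene from a flat arene. Gain: from a homochiral, densely functionalised cyclohexadiene to benzoic acid. Demand: regio- and enantioselectivity and arrest at the diol stage, which only the enzyme supplies.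

## Other disconnections considered

Alternative 1: Cut the C4=C5 bond. The forward key step would be a ring-closing metathesis (second-generation Grubbs catalyst) of an acyclic 1,7-diene A1, used in a suitably protected form, whose stereocentres would come from the carbohydrate pool and from a vinyl-metal addition to a ketone that creates C1. This is the first plan that comes to mind. It is not preferred because the all-trans C6–C1–C2–C3 tetrad does not coincide with a common pentose or hexose. At least one centre would therefore have to be inverted, and C1 would rest on substrate control in an addition to a ketone flanked by two alkoxy carbons, where chelation and Felkin control oppose each other. The five oxygens would need a full orthogonal protecting-group set, so the step count should be clearly higher, and the metathesis itself solves none of the stereochemistry.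

Alternative 2: Keep C1 achiral until late. Oxidative dearomatisation of the phenol A2 would give the prochiral p-quinol A3. A catalyst-controlled epoxidation of one of its two enantiotopic enones on the face anti to the hydroxyl would give A4, and a Wharton transposition would give the trans-dienediol A5, which already has the correct C1/C2 relationship. It is not preferred because the epoxidation must select an enantiotopic group and at the same time override the inherent hydroxyl-directed syn delivery in quinols. The Wharton step on a cross-conjugated epoxy dienone invites aromatisation. A5 would still need a trans-1,4 oxygenation of its diene, whereas singlet oxygen gives cis. The enzyme route sets C1 with a catalyst that is specific for exactly this substrate.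

Alternative 3: Cut C1–O and C6–O as an epoxide. A Sharpless asymmetric epoxidation (Ti(OiPr)4, dialkyl tartrate, t-BuOOH) of the Birch-type dienyl carbinol A6 would give the epoxy alcohol A7, to be opened at C6 by water at the end. It sets C1 and C6 elegantly but is not preferred: A7 has no oxygen at C2 or C3 and its alkene is at C3=C4. The plan would therefore still need a stereocontrolled oxidation of C2, an unactivated methylene next to the quaternary epoxide carbon, plus an alkene transposition. In the chosen plan the dioxygenase leaves the diene placed so that one cycloaddition delivers both missing oxygens.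

Key step: step 1

## Route

Step 1
Reactants: 1 benzoic acid
Product: 2 (1S,2R)-1,2-dihydroxycyclohexa-3,5-diene-1-carboxylic acid (1α,2α-cis-diol)
Conditions: whole cells of Ralstonia eutropha B9 (benzoate 1,2-dioxygenase active, diol dehydrogenase absent), 1 fed as sodium salt, fructose, aerated mineral medium, pH 7, 30 °C; then pH 3 at 0 °C, EtOAc extraction
Reagents that add atoms: dioxygen, O=O
Why: The reaction type is the known arene cis-dihydroxylation by a Rieske non-heme iron dioxygenase, here of the benzoate 1,2-dioxygenase class, which no small-molecule oxidant reproduces on an unactivated benzene ring. Electrons from NADH pass through the reductase and the [2Fe-2S] cluster to a mononuclear iron centre (divalent iron in the resting state), which binds O2 and delivers both oxygen atoms to the same face of the ipso/ortho C=C bond, so the diol is cis by mechanism. No ring is closed; the arene is dearomatised to a 1,3-diene spanning C3–C6. The two new stereocentres, C1 (quaternary, S) and C2 (R), are set by the enzyme: the bound carboxylate fixes both the site of attack (ipso/ortho, not ortho/meta) and the ring face that meets the iron–oxygen species. The step needs regioselectivity, enantiofacial selectivity and arrest at the diol; the first two come from the active site, the third from the blocked mutant, which lacks the dehydrogenase that would aromatise the diol to catechol. C1 is thereby the quaternary carbinol of the target in its final configuration, with all seven carbons in place. C2 is carried with the cis relative sense on purpose: it steers the facial course of step 5 and is inverted in step 8.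

Step 2
Reactants: 2 (1S,2R)-1,2-dihydroxycyclohexa-3,5-diene-1-carboxylic acid
Product: 3 1α,2α-O-isopropylidene ketal of 2 (cis-fused 2,2-dimethyl-1,3-dioxolane, free carboxylic acid)
Conditions: Me2C(OMe)2, TsOH·H2O (cat.), acetone, 0 °C → rt; Et3N quench
Reagents that add atoms: 2,2-dimethoxypropane, COC(C)(C)OC
Why: Acetal exchange on the cis-diol gives the cis-fused dioxolane; excess ketal keeps the medium anhydrous and catalytic acid at low temperature should avoid dehydrative aromatisation; no stereocentre is touched.

Step 3
Reactants: 3 acetonide acid
Product: 4 [1α,2α-(isopropylidenedioxy)cyclohexa-3,5-dien-1-yl]methanol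
Conditions: LiAlH4, THF, 0 °C → rt; aqueous NaOH work-up
Reagents that add atoms: none
Why: Hydride reduction of the carboxylic acid to the primary alcohol; the unconjugated diene and the ketal are inert to LiAlH4 and the basic work-up avoids acid-induced aromatisation.

Step 4
Reactants: 4 acetonide alcohol
Product: 5 [1α,2α-(isopropylidenedioxy)cyclohexa-3,5-dien-1-yl]methyl benzoate
Conditions: BzCl, Et3N, DMAP (cat.), CH2Cl2, 0 °C
Reagents that add atoms: benzoyl chloride, O=C(Cl)c1ccccc1
Why: Acylation of the only free hydroxyl installs the primary benzoate of the target.

Step 5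
Reactants: 5 diene acetonide benzoate
Product: 6 [3β,6β-epidioxy-1α,2α-(isopropylidenedioxy)cyclohex-4-en-1-yl]methyl benzoate (bicyclic endoperoxide)
Conditions: O2, tetraphenylporphyrin (cat.), visible light, CH2Cl2, −20 °C
Reagents that add atoms: dioxygen, O=O
Why: Singlet oxygen [4+2] cycloaddition is suprafacial on the diene, so the C3–O and C6–O bonds form on one face and the alkene moves to C4=C5. The cis-fused ketal with its endo methyl shields the α face, so addition should occur on the β face, setting C6 (final) and C3 (whose oxygen later becomes the C2 oxygen).

Step 6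
Reactants: 6 endoperoxide acetonide
Product: 7 (3β,6β-epidioxy-1α,2α-dihydroxycyclohex-4-en-1-yl)methyl benzoate
Conditions: CF3CO2H, H2O, THF, 0 °C → rt
Reagents that add atoms: none
Why: Acid hydrolysis of the ketal; with the diene consumed there is no aromatisation path, and a dialkyl peroxide bridge and a benzoate should tolerate dilute protic acid.

Step 7
Reactants: 7 endoperoxide diol
Product: 8 [3β,6β-epidioxy-1α-hydroxy-2α-(methanesulfonyloxy)cyclohex-4-en-1-yl]methyl benzoate
Conditions: MsCl, Et3N, CH2Cl2, −40 °C, short reaction time; cold aqueous NH4Cl quench
Reagents that add atoms: methanesulfonyl chloride, CS(=O)(=O)Cl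
Why: Sulfene-type mesylation is fast at −40 °C and takes the secondary C2 hydroxyl over the tertiary one; the low temperature suppresses amine-induced Kornblum–DeLaMare fragmentation of the peroxide.

Step 8
Reactants: 8 endoperoxide mesylate
Product: 10 (2β,3β-epoxy-1α,6β-dihydroxycyclohex-4-en-1-yl)methyl benzoate, via enediol mesylate 9 (not isolated)
Conditions: thiourea, MeOH, 0 °C → rt; evaporate, take up in CH2Cl2, filter; DBU, 0 °C
Reagents that add atoms: none
Why: Thiourea reduces the O–O bond to the cis-3β,6β-diol 9 without touching alkene, esters or mesylate, and is filtered off because it would convert an epoxide into a thiirane. With DBU the C3 alkoxide, trans to the C2 mesylate, closes the epoxide by intramolecular SN2 (Williamson type) with inversion at C2, so C2–O becomes β. The C1 hydroxyl is cis to the leaving group and the C6 hydroxyl could only form an oxetane, so only C3–O reacts.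

Step 9
Reactants: 10 epoxy diol
Product: 11 [6β-(tert-butyldimethylsilyloxy)-2β,3β-epoxy-1α-hydroxycyclohex-4-en-1-yl]methyl benzoate
Conditions: TBSCl, imidazole, DMAP (cat.), DMF, rt
Reagents that add atoms: tert-butyldimethylsilyl chloride, CC(C)(C)[Si](C)(C)Cl
Why: Silylation of the secondary allylic C6 hydroxyl; the tertiary C1 hydroxyl does not react with TBSCl under these conditions.

Step 10
Reactants: 11 silylated vinyl epoxide; 1 benzoic acid
Product: 12 [3α-(benzoyloxy)-6β-(tert-butyldimethylsilyloxy)-1α,2β-dihydroxycyclohex-4-en-1-yl]methyl benzoate
Conditions: PhCO2H (2 equiv), Ti(OiPr)4 (1.5 equiv), CH2Cl2, rt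
Reagents that add atoms: benzoic acid, OC(=O)c1ccccc1
Why: Ti(OiPr)4-mediated opening of a 2,3-epoxy alcohol by a carboxylic acid at the carbon remote from the carbinol is a known reaction type. Here it is reinforced by allylic activation of C3 and neopentyl-type shielding of C2; SN2 attack inverts C3, giving 3α-OBz and 2β-OH (trans).

Step 11
Reactants: 12 C2 alcohol
Product: 13 [2β-acetoxy-3α-(benzoyloxy)-6β-(tert-butyldimethylsilyloxy)-1α-hydroxycyclohex-4-en-1-yl]methyl benzoate
Conditions: Ac2O, pyridine, DMAP (cat.), CH2Cl2, 0 °C → rt
Reagents that add atoms: acetic anhydride, CC(=O)OC(C)=O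
Why: Acetylation of the only secondary hydroxyl; the tertiary C1 hydroxyl should stay free at this temperature and stoichiometry.

Step 12
Reactants: 13 silyl ether
Product: 14 [(1S,2R,5R,6S)-6-acetoxy-5-(benzoyloxy)-1,2-dihydroxycyclohex-3-en-1-yl]methyl benzoate (target)
Conditions: HF·pyridine, pyridine, THF, 0 °C → rt
Reagents that add atoms: none
Why: Fluoride-mediated desilylation under buffered, weakly acidic conditions frees the C6 hydroxyl without creating the alkoxides that would trigger acyl migration.

## Compound list

1 | benzoic acid | OC(=O)c1ccccc1 | starting material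
2 | (1S,2R)-1,2-dihydroxycyclohexa-3,5-diene-1-carboxylic acid | O[C@@H]1C=CC=C[C@@]1(O)C(=O)O | intermediate
3 | 1α,2α-O-isopropylidene ketal of 2, free acid | CC1(C)O[C@@H]2C=CC=C[C@@]2(O1)C(=O)O | intermediate
4 | [1α,2α-(isopropylidenedioxy)cyclohexa-3,5-dien-1-yl]methanol | CC1(C)O[C@@H]2C=CC=C[C@@]2(O1)CO | intermediate
5 | [1α,2α-(isopropylidenedioxy)cyclohexa-3,5-dien-1-yl]methyl benzoate | CC1(C)O[C@@H]2C=CC=C[C@@]2(O1)COC(=O)c1ccccc1 | intermediate
6 | [3β,6β-epidioxy-1α,2α-(isopropylidenedioxy)cyclohex-4-en-1-yl]methyl benzoate | CC1(C)O[C@@H]2[C@@H]3C=C[C@@H](OO3)[C@@]2(O1)COC(=O)c1ccccc1 | intermediate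
7 | (3β,6β-epidioxy-1α,2α-dihydroxycyclohex-4-en-1-yl)methyl benzoate | O[C@@H]1[C@@H]2C=C[C@@H](OO2)[C@@]1(O)COC(=O)c1ccccc1 | intermediate
8 | [3β,6β-epidioxy-1α-hydroxy-2α-(methanesulfonyloxy)cyclohex-4-en-1-yl]methyl benzoate | CS(=O)(=O)O[C@@H]1[C@@H]2C=C[C@@H](OO2)[C@@]1(O)COC(=O)c1ccccc1 | intermediate
9 | [1α,3β,6β-trihydroxy-2α-(methanesulfonyloxy)cyclohex-4-en-1-yl]methyl benzoate | CS(=O)(=O)O[C@@H]1[C@@H](O)C=C[C@@H](O)[C@@]1(O)COC(=O)c1ccccc1 | intermediate
10 | (2β,3β-epoxy-1α,6β-dihydroxycyclohex-4-en-1-yl)methyl benzoate | O1[C@H]2[C@@H]1C=C[C@@H](O)[C@@]2(O)COC(=O)c1ccccc1 | intermediate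
11 | [6β-(tert-butyldimethylsilyloxy)-2β,3β-epoxy-1α-hydroxycyclohex-4-en-1-yl]methyl benzoate | O1[C@H]2[C@@H]1C=C[C@@H](O[Si](C)(C)C(C)(C)C)[C@@]2(O)COC(=O)c1ccccc1 | intermediate
12 | [3α-(benzoyloxy)-6β-(tert-butyldimethylsilyloxy)-1α,2β-dihydroxycyclohex-4-en-1-yl]methyl benzoate | O[C@H]1[C@H](OC(=O)c2ccccc2)C=C[C@@H](O[Si](C)(C)C(C)(C)C)[C@@]1(O)COC(=O)c1ccccc1 | intermediate
13 | [2β-acetoxy-3α-(benzoyloxy)-6β-(tert-butyldimethylsilyloxy)-1α-hydroxycyclohex-4-en-1-yl]methyl benzoate | CC(=O)O[C@H]1[C@H](OC(=O)c2ccccc2)C=C[C@@H](O[Si](C)(C)C(C)(C)C)[C@@]1(O)COC(=O)c1ccccc1 | intermediate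
14 | [(1S,2R,5R,6S)-6-acetoxy-5-(benzoyloxy)-1,2-dihydroxycyclohex-3-en-1-yl]methyl benzoate | CC(=O)O[C@H]1[C@H](OC(=O)c2ccccc2)C=C[C@@H](O)[C@@]1(O)COC(=O)c1ccccc1 | target

## Step count and least certain steps

Total step count: 12. Longest linear sequence: 12 steps (fully linear from benzoic acid; benzoic acid is used a second time as the reagent of step 10).

Step 1 (key step). What may go wrong: dehydrogenation of the diol to catechol if the culture regains dehydrogenase activity, low conversion from substrate toxicity, or acid-promoted dehydration and rearomatisation of the diene-diol acid during the acidic extraction. The fallback replaces the enzyme by a chemical desymmetrisation; it sets out from 1 and returns at 2.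
- Birch reduction of 1 (Li, NH3, then NH4Cl) should give cyclohexa-2,5-diene-1-carboxylic acid F1.
- Esterification (MeI, K2CO3, DMF) should give methyl cyclohexa-2,5-diene-1-carboxylate F2.
- Enolate hydroxylation (LDA, THF, −78 °C, then 2-(phenylsulfonyl)-3-phenyloxaziridine) should give the prochiral bis-allylic tertiary alcohol methyl 1-hydroxycyclohexa-2,5-diene-1-carboxylate F3.
- A hydroxyl-directed desymmetrising epoxidation (VO(OiPr)3 with a chiral bishydroxamic acid ligand, cumene hydroperoxide) should give the syn epoxy alcohol methyl 2α,3α-epoxy-1α-hydroxycyclohex-5-ene-1-carboxylate F4. The ligand enantiomer selects which of the two enantiotopic alkenes reacts.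
- Base-induced eliminative opening of the epoxide (LDA, THF, −78 → 0 °C; removal of the allylic C4 proton) should give methyl (1S,2R)-1,2-dihydroxycyclohexa-3,5-diene-1-carboxylate F5.
- Saponification (LiOH, THF/H2O, 0 °C) returns 2.

Step 6. What may go wrong: acid-induced fragmentation or rearrangement of the peroxide bridge, or sluggish cleavage of the hindered cis-fused ketal at the tertiary centre, so that forcing conditions are needed. The fallback removes acid from this stage by masking the diol as a cyclic boronate; it sets out from 2 and returns at 7.
- LiAlH4 reduction of 2 (THF, 0 °C → rt) should give the triol 1-(hydroxymethyl)cyclohexa-3,5-diene-1α,2α-diol F6.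
- BzCl with 2,4,6-collidine at −40 °C should acylate the primary hydroxyl to give (1α,2α-dihydroxycyclohexa-3,5-dien-1-yl)methyl benzoate F7.
- PhB(OH)2 (MgSO4, CH2Cl2) should give the cyclic phenylboronate F8.
- Photooxygenation as in step 5 should give the phenylboronate endoperoxide F9. The flat boronate shields the α face less than the ketal does, so facial selectivity is the weak point of this detour.
- Transesterification with pinacol at rt releases 7 under neutral conditions.

Step 10. What may go wrong: attack of benzoate at C5 in the SN2′ sense or at C2, Payne-type migration of the epoxide towards C1 through the tertiary alkoxide, or loss of the silyl ether under the Lewis acid followed by over-acylation in step 11. The fallback uses a C6 carbonyl instead of a silyl ether as the masking group, which also makes C3 a vinylogous α-keto position; it sets out from 10 and returns at 14.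
- MnO2 (CH2Cl2, rt) should oxidise the allylic C6 hydroxyl to the epoxy enone (2β,3β-epoxy-1α-hydroxy-6-oxocyclohex-4-en-1-yl)methyl benzoate F10.
- PhCO2H with catalytic PhCO2Cs (DMF, 40 °C) should open the epoxide at C3 with inversion to give the hydroxy benzoate enone F11.
- Ac2O, pyridine and DMAP should give the acetate enone F12.
- NaBH4 with CeCl3·7H2O (MeOH, −78 °C) should reduce the ketone from the α face, anti to the axial CH2OBz arm of the chelated α-hydroxy ketone, to give 14. The facial course of this hydride addition is the uncertainty of the detour.

## Further compounds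

F1 | step 1 | cyclohexa-2,5-diene-1-carboxylic acid | OC(=O)C1C=CCC=C1
F2 | step 1 | methyl cyclohexa-2,5-diene-1-carboxylate | COC(=O)C1C=CCC=C1
F3 | step 1 | methyl 1-hydroxycyclohexa-2,5-diene-1-carboxylate | COC(=O)C1(O)C=CCC=C1
F4 | step 1 | methyl 2α,3α-epoxy-1α-hydroxycyclohex-5-ene-1-carboxylate | O1[C@@H]2[C@H]1CC=C[C@@]2(O)C(=O)OC
F5 | step 1 | methyl (1S,2R)-1,2-dihydroxycyclohexa-3,5-diene-1-carboxylate | O[C@@H]1C=CC=C[C@@]1(O)C(=O)OC
F6 | step 6 | 1-(hydroxymethyl)cyclohexa-3,5-diene-1α,2α-diol | O[C@@H]1C=CC=C[C@@]1(O)CO
F7 | step 6 | (1α,2α-dihydroxycyclohexa-3,5-dien-1-yl)methyl benzoate | O[C@@H]1C=CC=C[C@@]1(O)COC(=O)c1ccccc1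
F8 | step 6 | cyclic 1α,2α-phenylboronate of F7 | B1(c2ccccc2)O[C@@H]2C=CC=C[C@@]2(O1)COC(=O)c1ccccc1
F9 | step 6 | 3β,6β-endoperoxide of F8 | B1(c2ccccc2)O[C@@H]2[C@@H]3C=C[C@@H](OO3)[C@@]2(O1)COC(=O)c1ccccc1
F10 | step 10 | (2β,3β-epoxy-1α-hydroxy-6-oxocyclohex-4-en-1-yl)methyl benzoate | O1[C@H]2[C@@H]1C=CC(=O)[C@@]2(O)COC(=O)c1ccccc1
F11 | step 10 | [3α-(benzoyloxy)-1α,2β-dihydroxy-6-oxocyclohex-4-en-1-yl]methyl benzoate | O[C@H]1[C@H](OC(=O)c2ccccc2)C=CC(=O)[C@@]1(O)COC(=O)c1ccccc1
F12 | step 10 | [2β-acetoxy-3α-(benzoyloxy)-1α-hydroxy-6-oxocyclohex-4-en-1-yl]methyl benzoate | CC(=O)O[C@H]1[C@H](OC(=O)c2ccccc2)C=CC(=O)[C@@]1(O)COC(=O)c1ccccc1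
A1 | alternative 1 | acyclic octa-1,7-diene carrying the ester pattern of the target (metathesis precursor, shown unprotected) | C=C[C@@H](OC(=O)c1ccccc1)[C@H](OC(C)=O)[C@](O)(COC(=O)c1ccccc1)[C@H](O)C=C
A2 | alternative 2 | 4-hydroxybenzyl benzoate | Oc1ccc(COC(=O)c2ccccc2)cc1
A3 | alternative 2 | 4-(benzoyloxymethyl)-4-hydroxycyclohexa-2,5-dien-1-one (p-quinol) | O=C1C=CC(O)(COC(=O)c2ccccc2)C=C1
A4 | alternative 2 | mono-epoxide of A3, epoxide anti to the hydroxyl | O1[C@H]2[C@@H]1C(=O)C=C[C@@]2(O)COC(=O)c1ccccc1
A5 | alternative 2 | (1α,2β-dihydroxycyclohexa-3,5-dien-1-yl)methyl benzoate (trans-dienediol) | O[C@H]1C=CC=C[C@@]1(O)COC(=O)c1ccccc1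
A6 | alternative 3 | (cyclohexa-1,4-dien-1-yl)methanol | OCC1=CCC=CC1
A7 | alternative 3 | (1α,6α-epoxycyclohex-3-en-1-yl)methanol, single enantiomer | OC[C@@]12CC=CC[C@@H]1O2
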